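**Plan**
- Retrosynthesis: the benzyl group on O3' comes off last. Ring C is then cut at O1–C8a, C4–C4a and O1–C2, leaving a 3,4,5-trimethoxybenzyne (ring A) and an arylpropiolic acid that carries ring B together with C2, C3 and C4.
- Enabling feature: in ring A, O1 (on C8a) and the carbonyl carbon C4 (on C4a) sit on neighbouring carbons, which is what an aryne delivers in one event. The C5 methoxy group beside C4a polarises that aryne so that oxygen goes to C8a.
- Forward, ring A: 3,4,5-trimethoxyphenol is converted into the ortho-silylaryl triflate in two steps.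
- Forward, ring B: syringol is benzylated, formylated and iodinated. The formyl group is then exchanged for the fourth oxygen (Dakin oxidation, methylation) and the iodide for the propiolic acid unit; the symmetric OMe–OBn–OMe triad removes any regiochemical ambiguity.
- Ring order: rings A and B come from benzenoid starting materials. Ring C is the only ring made, in the aryne step, and hydrogenolysis ends the route.
- Stereochemistry: the target has no stereocentre and no stereogenic double bond, so none has to be set.

Key step: step 9

Numbering used: flavone locants O1, C2–C4, C4a, C5–C8, C8a for rings C and A; primed locants for ring B.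

**Step 1**
Reactants: 1 3,4,5-trimethoxyphenol
Product: 2 2-bromo-3,4,5-trimethoxyphenol
Conditions: NBS (1.0 equiv), CH2Cl2, −78 to 0 °C
Reagents that add atoms: N-bromosuccinimide, O=C1CCC(=O)N1Br
Why: Electrophilic aromatic bromination of a phenol whose para position is blocked and whose two ortho positions are equivalent, so one equivalent of NBS at low temperature should give a single monobromide without oxidising the electron-rich ring.

**Step 2**
Reactants: 2 2-bromo-3,4,5-trimethoxyphenol
Product: 5 3,4,5-trimethoxy-2-(trimethylsilyl)phenyl trifluoromethanesulfonate, via aryl trimethylsilyl ether 3 (not isolated), via lithium 2-silylphenoxide 4 (not isolated)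
Conditions: HMDS, THF, reflux, then evaporation; n-BuLi, THF, −100 to −80 °C; Tf2O, −100 °C to rt
Reagents that add atoms: hexamethyldisilazane, C[Si](C)(C)N[Si](C)(C)C; trifluoromethanesulfonic anhydride, O=S(=O)(OS(=O)(=O)C(F)(F)F)C(F)(F)F
Why: O-silylation followed by bromine–lithium exchange triggers a retro-Brook 1,3-shift of silicon from oxygen to the ortho carbon, and the resulting lithium phenoxide is trapped by Tf2O, the standard sequence to ortho-silylaryl triflates.

**Step 3**
Reactants: 6 2,6-dimethoxyphenol (syringol)
Product: 7 2-(benzyloxy)-1,3-dimethoxybenzene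
Conditions: BnBr, K2CO3, DMF, 60 °C
Reagents that add atoms: benzyl bromide, BrCc1ccccc1
Why: Williamson ether synthesis installs a benzyl group that should withstand organolithium, peracid, fluoride and palladium coupling and can be removed at the end by hydrogenolysis without touching the six methyl ethers.

**Step 4**
Reactants: 7 2-(benzyloxy)-1,3-dimethoxybenzene
Product: 9 3-(benzyloxy)-2,4-dimethoxybenzaldehyde, via aryl iminium salt 8 (not isolated)
Conditions: POCl3, DMF, 0 to 80 °C; then ice–water
Reagents that add atoms: N,N-dimethylformamide, CN(C)C=O; water, O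
Why: Vilsmeier–Haack formylation in which the chloroiminium ion attacks C4 (equivalent to C6 by symmetry), ortho to one methoxy and para to the other, whereas C5 is only para to the twisted benzyloxy group; the iminium salt is hydrolysed on aqueous work-up.

**Step 5**
Reactants: 9 3-(benzyloxy)-2,4-dimethoxybenzaldehyde
Product: 10 3-(benzyloxy)-5-iodo-2,4-dimethoxybenzaldehyde
Conditions: I2, AgO2CCF3, CH2Cl2, 0 °C to rt, dark
Reagents that add atoms: iodine, II
Why: Electrophilic aromatic iodination by the acyl hypoiodite formed from I2 and AgO2CCF3 should go to C5, which is ortho to the 4-methoxy, para to the 2-methoxy and meta to the formyl group, while C6 is deactivated by the adjacent formyl group.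

**Step 6**
Reactants: 10 3-(benzyloxy)-5-iodo-2,4-dimethoxybenzaldehyde
Product: 12 3-(benzyloxy)-5-iodo-2,4-dimethoxyphenol, via aryl formate 11 (not isolated)
Conditions: mCPBA, CH2Cl2, 0 °C to rt, Na2S2O3/NaHCO3 wash; then Et3N (cat.), MeOH, rt
Reagents that add atoms: meta-chloroperoxybenzoic acid, OOC(=O)c1cccc(Cl)c1
Why: Dakin-type Baeyer–Villiger oxidation in which the ortho and para methoxy groups make the aryl group migrate in the Criegee adduct, giving the aryl formate that base-catalysed methanolysis cleaves to the phenol, so the formyl carbon is exchanged for the future O5'.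

**Step 7**
Reactants: 12 3-(benzyloxy)-5-iodo-2,4-dimethoxyphenol
Product: 13 3-(benzyloxy)-1-iodo-2,4,5-trimethoxybenzene
Conditions: MeI, K2CO3, acetone, reflux
Reagents that add atoms: iodomethane, CI
Why: Williamson O-methylation of the phenoxide completes the 2',4',5'-trimethoxy pattern around the benzyl-protected 3'-oxygen.

**Step 8**
Reactants: 13 3-(benzyloxy)-1-iodo-2,4,5-trimethoxybenzene; 14 propiolic acid
Product: 15 3-[3-(benzyloxy)-2,4,5-trimethoxyphenyl]propiolic acid
Conditions: Pd(PPh3)4 (5 mol %), DBU (2.5 equiv), DMSO, 35 °C; then cold 1 M HCl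
Reagents that add atoms: none
Why: Copper-free Sonogashira-type coupling of an aryl iodide with propiolic acid, in which oxidative addition to zerovalent palladium is fast even for this electron-rich ring and the mild temperature should keep the arylpropiolic acid from losing CO2.

**Step 9**
Reactants: 5 3,4,5-trimethoxy-2-(trimethylsilyl)phenyl trifluoromethanesulfonate (1.5 equiv); 15 3-[3-(benzyloxy)-2,4,5-trimethoxyphenyl]propiolic acid
Product: 18 2-[3-(benzyloxy)-2,4,5-trimethoxyphenyl]-5,6,7-trimethoxy-4H-chromen-4-one, via 3,4,5-trimethoxybenzyne 16 (not isolated), via ortho-acyl phenoxide 17 (not isolated)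
Conditions: CsF (4 equiv), THF, 125 °C, sealed tube
Reagents that add atoms: none
Why: Fluoride removes the silyl group of 5 and triflate leaves to give aryne 16; the cesium carboxylate of 15 adds through oxygen to the aryne carbon remote from the methoxy group (future C8a), and the aryl anion at the neighbouring carbon (future C4a) attacks the ester carbonyl through a four-membered alkoxide that opens to phenoxide 17, a net aryne insertion into the C–O bond of the acid that forms O1–C8a and C4–C4a. Phenoxide 17 then adds to the β-carbon of the ynone in a 6-endo-dig oxa-Michael closure (O1–C2) that makes ring C, and protonation at C3 gives the chromone. The closest known reaction is the fluoride-mediated addition of carboxylic acids to arynes with acyl migration to ortho-hydroxyaryl ketones, which with alkynoic acids is known to run on to flavones. No stereocentre is formed. The step needs regioselective addition to the unsymmetrical aryne, which the methoxy group flanking the triple bond secures by its inductive effect and the attendant ring distortion, sending the nucleophile to the distal carbon so that the 5,6,7- and not the 6,7,8-trimethoxy pattern results. It also needs 6-endo over 5-exo closure (flavone, not aurone), which the conjugate-acceptor polarisation of the ynone under aprotic conditions favours.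

**Step 10**
Reactants: 18 2-[3-(benzyloxy)-2,4,5-trimethoxyphenyl]-5,6,7-trimethoxy-4H-chromen-4-one
Product: 19 Agecorynin G, 2-(3-hydroxy-2,4,5-trimethoxyphenyl)-5,6,7-trimethoxy-4H-chromen-4-one
Conditions: H2 (1 atm), 10% Pd/C, EtOAc–MeOH, rt
Reagents that add atoms: none
Why: Hydrogenolysis of the benzyl aryl ether over Pd/C frees the 3'-hydroxyl, the methyl ethers being inert and the reaction being stopped after one equivalent of hydrogen so that the C2–C3 double bond of the chromone is kept.

**Compound list**
1 | 3,4,5-trimethoxyphenol | COc1cc(O)cc(OC)c1OC | starting material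
2 | 2-bromo-3,4,5-trimethoxyphenol | COc1cc(O)c(Br)c(OC)c1OC | intermediate
3 | (2-bromo-3,4,5-trimethoxyphenoxy)trimethylsilane | COc1cc(O[Si](C)(C)C)c(Br)c(OC)c1OC | intermediate
4 | lithium 3,4,5-trimethoxy-2-(trimethylsilyl)phenoxide | COc1cc([O-])c([Si](C)(C)C)c(OC)c1OC.[Li+] | intermediate
5 | 3,4,5-trimethoxy-2-(trimethylsilyl)phenyl trifluoromethanesulfonate | COc1cc(OS(=O)(=O)C(F)(F)F)c([Si](C)(C)C)c(OC)c1OC | intermediate
6 | 2,6-dimethoxyphenol (syringol) | COc1cccc(OC)c1O | starting material
7 | 2-(benzyloxy)-1,3-dimethoxybenzene | COc1cccc(OC)c1OCc1ccccc1 | intermediate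
8 | N-{[3-(benzyloxy)-2,4-dimethoxyphenyl]methylidene}-N-methylmethanaminium chloride (iminium salt, drawn as its chloride) | COc1ccc(C=[N+](C)C)c(OC)c1OCc1ccccc1.[Cl-] | intermediate
9 | 3-(benzyloxy)-2,4-dimethoxybenzaldehyde | COc1ccc(C=O)c(OC)c1OCc1ccccc1 | intermediate
10 | 3-(benzyloxy)-5-iodo-2,4-dimethoxybenzaldehyde | COc1c(I)cc(C=O)c(OC)c1OCc1ccccc1 | intermediate
11 | 3-(benzyloxy)-5-iodo-2,4-dimethoxyphenyl formate | COc1c(I)cc(OC=O)c(OC)c1OCc1ccccc1 | intermediate
12 | 3-(benzyloxy)-5-iodo-2,4-dimethoxyphenol | COc1c(I)cc(O)c(OC)c1OCc1ccccc1 | intermediate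
13 | 3-(benzyloxy)-1-iodo-2,4,5-trimethoxybenzene | COc1cc(I)c(OC)c(OCc2ccccc2)c1OC | intermediate
14 | propiolic acid | OC(=O)C#C | starting material
15 | 3-[3-(benzyloxy)-2,4,5-trimethoxyphenyl]propiolic acid | OC(=O)C#Cc1cc(OC)c(OC)c(OCc2ccccc2)c1OC | intermediate
16 | 3,4,5-trimethoxybenzyne (1,2-didehydro-3,4,5-trimethoxybenzene) | COC1=C(OC)C(OC)=CC#C1 | intermediate
17 | cesium 2-{3-[3-(benzyloxy)-2,4,5-trimethoxyphenyl]prop-2-ynoyl}-3,4,5-trimethoxyphenoxide | COc1cc(C#CC(=O)c2c([O-])cc(OC)c(OC)c2OC)c(OC)c(OCc2ccccc2)c1OC.[Cs+] | intermediate
18 | 2-[3-(benzyloxy)-2,4,5-trimethoxyphenyl]-5,6,7-trimethoxy-4H-chromen-4-one | COc1cc(-c2cc(=O)c3c(OC)c(OC)c(OC)cc3o2)c(OC)c(OCc2ccccc2)c1OC | intermediate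
19 | Agecorynin G, 2-(3-hydroxy-2,4,5-trimethoxyphenyl)-5,6,7-trimethoxy-4H-chromen-4-one | COc1cc(-c2cc(=O)c3c(OC)c(OC)c(OC)cc3o2)c(OC)c(O)c1OC | target

**Count**
Total steps: 10. Longest linear sequence: 8 steps (steps 3 to 10, from syringol); the ring A branch (steps 1 and 2) joins at step 9.

**Steps most likely to fail**

Step 9. At 125 °C the cesium arylpropiolate may lose CO2 before it meets the aryne, and simple protonation of the aryl anion (O-arylation without acyl shift) may compete with the insertion. The fallback keeps the same three bonds but lowers the oxidation level of the three-carbon unit. It sets out from 13 and 5 and comes back at 18. Mizoroki–Heck coupling of 13 with acrylic acid (Pd(OAc)2, P(o-tol)3, Et3N, DMF, 90 °C) should give (E)-3-[3-(benzyloxy)-2,4,5-trimethoxyphenyl]acrylic acid F1, which cannot decarboxylate in this way. Treating F1 with 5 and CsF in THF at 125 °C should lead, by the same aryne C–O insertion and a 6-endo-trig oxa-Michael closure, to racemic 2-[3-(benzyloxy)-2,4,5-trimethoxyphenyl]-5,6,7-trimethoxychroman-4-one F2. Dehydrogenation with catalytic I2 in DMSO at 120 °C, which also converts any ring-opened 2'-hydroxychalcone, should then give 18.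

Step 8. The arylpropiolic acid may decarboxylate under the basic palladium conditions and couple a second time to a diarylalkyne, or the ortho-substituted iodide may couple sluggishly. The fallback builds the alkyne and the carboxyl group separately. It sets out from 13 and comes back at 15. Sonogashira coupling of 13 with trimethylsilylacetylene (Pd(PPh3)2Cl2, CuI, Et3N, THF, 50 °C) should give {[3-(benzyloxy)-2,4,5-trimethoxyphenyl]ethynyl}trimethylsilane F3. Desilylation with catalytic K2CO3 in MeOH gives 3-(benzyloxy)-1-ethynyl-2,4,5-trimethoxybenzene F4. Deprotonation with n-BuLi in THF at −78 °C, quenching with CO2 and cold acidic work-up returns 15.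

Step 4. The benzyl ether may be lost under hot POCl3/DMF, or the only moderately activated ring may be attacked too slowly. The fallback replaces electrophilic formylation by halogen–metal exchange. It sets out from 7 and comes back at 9. Bromination of 7 with NBS in MeCN at 0 °C to rt should give 2-(benzyloxy)-4-bromo-1,3-dimethoxybenzene F5 with the same ortho/para control. Bromine–lithium exchange with n-BuLi in THF at −78 °C, quenching with DMF and aqueous work-up gives 9.

**Further compounds**
F1 | step 9 | (E)-3-[3-(benzyloxy)-2,4,5-trimethoxyphenyl]acrylic acid | OC(=O)/C=C/c1cc(OC)c(OC)c(OCc2ccccc2)c1OC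
F2 | step 9 | (±)-2-[3-(benzyloxy)-2,4,5-trimethoxyphenyl]-5,6,7-trimethoxychroman-4-one (racemic) | COc1cc(C2CC(=O)c3c(OC)c(OC)c(OC)cc3O2)c(OC)c(OCc2ccccc2)c1OC
F3 | step 8 | {[3-(benzyloxy)-2,4,5-trimethoxyphenyl]ethynyl}trimethylsilane | C[Si](C)(C)C#Cc1cc(OC)c(OC)c(OCc2ccccc2)c1OC
F4 | step 8 | 3-(benzyloxy)-1-ethynyl-2,4,5-trimethoxybenzene | C#Cc1cc(OC)c(OC)c(OCc2ccccc2)c1OC
F5 | step 4 | 2-(benzyloxy)-4-bromo-1,3-dimethoxybenzene | COc1ccc(Br)c(OC)c1OCc1ccccc1
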